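## Retrosynthetic overview
- The final step is a Heck olefination of an aryl bromide with acrylic acid, so the acrylic acid is installed last. Before that, the C3 ester is reduced to CH₂OH, and the trans configuration comes from base epimerization of the cis ester at C3.
- The key step is dearomative asymmetric hydrogenation of the furan ring of a 2-aryl-3-carbomethoxybenzofuran. It sets C2 and C3 together as the cis ester.
- The benzofuran is built in one Cu-mediated step from a 2-iodophenol and an aroyl-acetate (C-arylation, then cyclodehydration).
- Both partners come from cheap guaiacol-type feedstocks (4-bromoguaiacol and acetovanillone). The only ring formed in the sequence is the furan ring, and it is formed as an aromatic ring first and then dearomatized.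

**Assumptions:** the target is the trans-(2S,3R) isomer. The phenols are left unprotected throughout. The PhTRAP enantiomer given in Step 4 is assumed to deliver 2S, and the other enantiomer would be used if it does not.

## Route

**Step 1**
Reactants: 1 (4-bromo-2-methoxyphenol)
Product: 2 (4-bromo-2-iodo-6-methoxyphenol)
Conditions: NIS, cat. TsOH, MeCN, 0 → 25 °C
Reagents that add atoms: N-iodosuccinimide, O=C1CCC(=O)N1I (adds I)
Why: Electrophilic aromatic iodination goes ortho to the strongly directing OH, at the only free ortho position; no stereocentre is involved.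

**Step 2**
Reactants: 3 (acetovanillone, 1-(4-hydroxy-3-methoxyphenyl)ethanone)
Product: 4 (methyl 3-(4-hydroxy-3-methoxyphenyl)-3-oxopropanoate)
Conditions: NaH (3 equiv), dimethyl carbonate, THF, 65 °C; then aq. HCl
Reagents that add atoms: dimethyl carbonate, COC(=O)OC (adds CO₂Me)
Why: This is a crossed Claisen-type methoxycarbonylation of the ketone enolate; the extra NaH simply masks the phenol.

**Step 3**
Reactants: 2 (4-bromo-2-iodo-6-methoxyphenol) and 4 (β-ketoester)
Product: 5 (methyl 5-bromo-2-(4-hydroxy-3-methoxyphenyl)-7-methoxybenzofuran-3-carboxylate)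
Conditions: CuI (10 mol%), 2-picolinic acid (20 mol%), Cs₂CO₃, DMSO, 90 °C; then cat. TsOH, 60 °C
Reagents that add atoms: none
Why: Hurtley-type Cu-catalysed C-arylation of the β-ketoester occurs at C–I in preference to C–Br. The ortho-OH then adds to the ketone and dehydrates (benzofuran annulation), which places the aryl group at C2 and the ester at C3.

**Step 4 (key step)**
Reactants: 5
Product: 6 (methyl (2S,3R)-5-bromo-2-(4-hydroxy-3-methoxyphenyl)-7-methoxy-2,3-dihydrobenzofuran-3-carboxylate, cis)
Conditions: [Ru(η³-methallyl)₂(cod)] (5 mol%), (S,S)-(R,R)-PhTRAP (5.5 mol%), Et₃N (10 mol%), iPrOH, H₂ (50 atm), 80 °C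
Reagents that add atoms: none (H₂ adds hydrogen only)
Why: Proposed new method: the furan ring of the benzofuran is dearomatized by a chiral Ru–PhTRAP catalyst, with the 3-ester (and the ortho O) anchoring the substrate so that hydride and proton are delivered syn to one enantioface. This sets C2 as S and gives the cis isomer. The closest known reaction is Ru/Ir-catalysed asymmetric hydrogenation of 2-substituted and 2,3-disubstituted benzofurans; here it is extended to a tetrasubstituted 2-aryl-3-ester substrate.

**Step 5**
Reactants: 6
Product: 7 (methyl (2S,3S)-5-bromo-2-(4-hydroxy-3-methoxyphenyl)-7-methoxy-2,3-dihydrobenzofuran-3-carboxylate, trans)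
Conditions: NaOMe (2.5 equiv), MeOH, 25 °C
Reagents that add atoms: none (isomerization)
Why: C3–H is benzylic and α to the ester, so enolization epimerizes it to the more stable trans isomer. C2 is not acidic and is untouched, and E1cB ring opening is stereoelectronically poor in the five-membered ring, so the enantiomeric purity is retained.

**Step 6**
Reactants: 7
Product: 8 ((2S,3R)-5-bromo-2-(4-hydroxy-3-methoxyphenyl)-7-methoxy-2,3-dihydrobenzofuran-3-yl)methanol, trans)
Conditions: LiAlH₄ (4 equiv), THF, 0 → 25 °C
Reagents that add atoms: none (hydride only)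
Why: Ester-to-primary-alcohol reduction, with no stereocentre affected. The aryl bromide survives at this temperature, and the free phenols only consume hydride. The CIP label at C3 changes from S to R only because CO₂Me becomes CH₂OH, not because the geometry changes.

**Step 7**
Reactants: 8 and 9 (acrylic acid)
Product: 10 (target, (E)-3-[(2S,3R)-3-(hydroxymethyl)-2-(4-hydroxy-3-methoxyphenyl)-7-methoxy-2,3-dihydrobenzofuran-5-yl]acrylic acid)
Conditions: Pd(OAc)₂ (5 mol%), P(o-tol)₃ (10 mol%), Et₃N (4 equiv), DMF, 110 °C; then aq. HCl workup
Reagents that add atoms: none (acrylic acid is the numbered reactant)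
Why: Mizoroki–Heck coupling of the aryl bromide with acrylic acid gives the E-cinnamic acid selectively (β-hydride elimination). Free OH and CO₂H groups are tolerated, and no stereocentre is touched because C3 now bears CH₂OH, which is not acidic.

## Compound list
1 | 4-bromo-2-methoxyphenol | COc1cc(Br)ccc1O | starting material
2 | 4-bromo-2-iodo-6-methoxyphenol | COc1cc(Br)cc(I)c1O | intermediate
3 | acetovanillone | COc1cc(C(C)=O)ccc1O | starting material
4 | methyl 3-(4-hydroxy-3-methoxyphenyl)-3-oxopropanoate | COC(=O)CC(=O)c1ccc(O)c(OC)c1 | intermediate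
5 | methyl 5-bromo-2-(4-hydroxy-3-methoxyphenyl)-7-methoxybenzofuran-3-carboxylate | COC(=O)c1c(-c2ccc(O)c(OC)c2)oc2c(OC)cc(Br)cc12 | intermediate
6 | methyl (2S,3R)-5-bromo-2-(4-hydroxy-3-methoxyphenyl)-7-methoxy-2,3-dihydrobenzofuran-3-carboxylate (cis) | COc1cc([C@H]2Oc3c(OC)cc(Br)cc3[C@H]2C(=O)OC)ccc1O | intermediate
7 | methyl (2S,3S)-5-bromo-2-(4-hydroxy-3-methoxyphenyl)-7-methoxy-2,3-dihydrobenzofuran-3-carboxylate (trans) | COc1cc([C@H]2Oc3c(OC)cc(Br)cc3[C@@H]2C(=O)OC)ccc1O | intermediate
8 | [(2S,3R)-5-bromo-2-(4-hydroxy-3-methoxyphenyl)-7-methoxy-2,3-dihydrobenzofuran-3-yl]methanol | COc1cc([C@H]2Oc3c(OC)cc(Br)cc3[C@@H]2CO)ccc1O | intermediate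
9 | acrylic acid | C=CC(=O)O | starting material
10 | (E)-3-[(2S,3R)-3-(hydroxymethyl)-2-(4-hydroxy-3-methoxyphenyl)-7-methoxy-2,3-dihydrobenzofuran-5-yl]acrylic acid | COc1cc([C@H]2Oc3c(OC)cc(/C=C/C(=O)O)cc3[C@@H]2CO)ccc1O | target

## Totals
- Total steps: 7.
- Longest linear sequence: 6 steps (1 → 2 → 5 → 6 → 7 → 8 → 10).

## Three steps most likely to fail
1. **Step 4 (asymmetric dearomative hydrogenation).** The tetrasubstituted, push-pull benzofuran may be unreactive or may lose bromine.
   - Fallback: change the approach to a Rh₂(PTAD)₄-catalysed intramolecular C–H insertion of an aryl diazoacetate carrying an ortho O-(4-acyloxy-3-methoxybenzyl) ether, using the catalyst enantiomer that delivers the drawn configuration of 7. This builds the trans 2-aryl-3-carbomethoxy dihydrobenzofuran directly and enantioselectively, and it rejoins the route at compound 7.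
2. **Step 3 (Cu coupling and cyclization).** Two free phenols could give competing O-arylation, and the C–Br bond could be lost.
   - Fallback: replace the Ullmann coupling with an oxidative C–H/C–H coupling of 4-bromoguaiacol and ketoester 4 (PIFA or FeCl₃). Then close the ring by acid-mediated cyclodehydration.
3. **Step 7 (Heck).** The electron-rich aryl bromide is sluggish, and the benzylic ether could ionize at 110 °C.
   - Fallback: convert Br to CHO by Pd-catalysed formylation (HCO₂H/Ac₂O, Pd). Then build the acrylic acid by Knoevenagel–Doebner condensation (malonic acid, pyridine/piperidine, 80 °C) on the aldehyde.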